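The trap in cedar and birch is the time axis: between 4.00 min and 50.0 min each column wanders by about its scatter of 1 percentage point, yet the two runs stand far apart. So draw the curve against depth, not time.

| setting | cedar | birch | summer | autumn |
|---|---|---|---|---|
| left-handed substrate | 0.020 M | 0.020 M | 0.020 M | 0.020 M |
| right-handed substrate | 0.020 M | 0.020 M | 0.020 M | 0.020 M |
| partner | 0.017 M | 0.043 M | 0.0240 M | 0.0600 M |
| catalyst | 0.34 mM | 0.34 mM | 0.34 mM | 0.34 mM |
| remark | run made earlier | run made earlier |  |  |
| time |  |  | 50 min | 50 min |

| run | time / min | left-handed substrate / % | right-handed substrate / % | left-handed product / % | right-handed product / % |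
|---|---|---|---|---|---|
| cedar | 4.00 | 19.5 | 46.3 | 29.9 | 3.3 |
| cedar | 12.0 | 18.2 | 47.4 | 30.3 | 1.3 |
| cedar | 25.0 | 18.3 | 47.1 | 30.8 | 2.5 |
| cedar | 40.0 | 19.4 | 47.0 | 32.5 | 3.1 |
| cedar | 50.0 | 17.6 | 47.3 | 30.7 | 1.8 |
| birch | 4.00 | 4.4 | 41.1 | 48.6 | 9.6 |
| birch | 12.0 | 1.7 | 41.7 | 47.6 | 10.3 |
| birch | 25.0 | 2.6 | 40.0 | 47.0 | 8.2 |
| birch | 40.0 | 0.7 | 41.1 | 48.1 | 9.2 |
| birch | 50.0 | 1.7 | 40.2 | 47.6 | 10.8 |

(each reading ± 1 percentage point)

- which of these there is most of at the end, counted by the substrate in it, summer (right-handed product / left-handed product / left-handed substrate / right-handed substrate)
- which of these there is most of at the end, counted by the substrate in it, autumn (right-handed product / left-handed product / left-handed substrate / right-handed substrate)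
- how much there is at the end of the one of these that leads, in percent of the left-handed substrate and right-handed substrate together charged: summer
- how much there is at the end of the one of these that leads, in percent of the left-handed substrate and right-handed substrate together charged: autumn

Let depth τ be the natural log of left-handed substrate charged over left-handed substrate present. In the proposed steps both substrates meet the same [partner] and [catalyst], so the right-handed depth stays a fixed fraction of τ. Cedar averages 18.6% left-handed and 47.0% right-handed substrate, each charged at 0.5 of the total.

s = ln(left-handed share left) / ln(right-handed share left) = 16.1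

This s, the left-handed depth over the right-handed depth, here a reading from cedar's means, is the selectivity factor. Birch's left-handed readings lie close to the scatter, so I take its depth from its right-handed mean of 40.8%.

Now the curve, reckoned by me:

Start: per unit of τ, left-handed product rises 0.5 of the total and right-handed substrate falls 3.11%.

Knee: cedar's depth is 0.989, where left-handed product has bent to 31.4%.

Crossing: left-handed product meets right-handed substrate at τ = 2.10, both near 43.9%.

Level: left-handed product runs towards 0.5 of the total, while right-handed substrate keeps falling.

Birch's depth is 3.26. A straight line through the two runs gives 87.5 M⁻¹ of depth per unit of partner charged.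

Summer: τ = 1.60, before the crossing, so right-handed substrate leads at 45.3%.

Autumn: τ = 4.75, past it, so left-handed product leads at 49.6%.

The forecast names right-handed substrate for summer at 45.5% (44.3% to 46.5%) and left-handed product for autumn at 49.6% (49% to 50%), holding that “the endpoints depend only on the partner charged”. My summer figure lies slightly below its figure.

The simulation gives right-handed substrate at 45.7% in summer and left-handed product at 49.6% in autumn.

    partner + catalyst + left-handed substrate → catalyst + left-handed product (k = 11000 M⁻² s⁻¹)
    partner + catalyst + right-handed substrate → catalyst + right-handed product (k = 670 M⁻² s⁻¹)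
    2 partner → homo dimer (k = 0.980 M⁻¹ s⁻¹)
    partner → decomposed reagent (k = 1.90 × 10⁻⁴ s⁻¹)

Summer keeps 23% of its left-handed substrate, and the root of order s of that share is 91.3%, against 91% of the right-handed substrate in the flask. The neighbour of summer, charged with 0.0060 M of partner, keeps 74% of its left-handed substrate, which is a depth of 0.300, before the crossing. The same root gives 98.1%, and that flask keeps 98% of its right-handed substrate.

The numbers in the tables were computed for substances that don't exist, and the scatter is random.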